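If you want G late in this flask, write the balance of the smaller charge first. With [Q] at 0.050 M and [L] at 0.0600 M, the flask holds 1.20 L per Q, so Q is the limiting reagent.

| flask | Q | L | remark | time | volume of the second phase over the first |
|---|---|---|---|---|---|
| eta | 0.050 M | 0.040 M | run made earlier |  |  |
| delta | 0.050 M | 0.090 M | run made earlier |  |  |
| gamma | 0.025 M | 0.060 M | run made earlier |  |  |
| flask | 0.050 M | 0.0600 M |  | 40 min | 0.25 |

- eta (time / min: G / %, Q / %): 3.00: 48, 41; 10.0: 56, 15; 15.0: 50, 17; 25.0: 46, 13; 40.0: 46, 9; 50.0: 46, 12
- delta (time / min: G / %, Q / %): 8.00: 72, 0; 15.0: 60, 0; 25.0: 58, 0; 30.0: 55, 3; 40.0: 57, 0; 50.0: 56, 0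
- gamma (time / min: G / %, Q / %): 10.0: 66, 1; 20.0: 57, 0; 30.0: 56, 5; 40.0: 58, 0; 50.0: 57, 0

(each reading ± 1.5 percentage points)

- G at 40 min, in percent of the Q charged
- part of the Q charged that has reacted at 40 min

- in the second phase: L; everything else is in the first
- charges count per volume of the first phase; a concentration in a rate is the amount of a species over the volume of its own phase; every rate counts per litre of the first phase
- the earlier runs hold the two phases in the same ratio of volumes as the flask asked about
- what has gone from Q into another species counts as reacted, even if it can come back

Take delta and gamma, both with L in excess. Their last two readings of G average 57.0%; call this the plateau share, the part of the Q that L can turn which stands as G once the hump is over. Test it on eta, whose L covers 0.800 of its Q: the product is 45.6%, and eta reads 46% at 40.0 min.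

Now draw G in the flask. Start steep: eta, with less L, reads 48% at 3.00 min, and a straight line from zero through that reading reaches the flask's level, 57.0%, after 3.56 min. Expect the curve to overshoot: the first readings of delta and gamma stand at 72% and 66%. Then read the fall in delta, where the excess over the share drops from 15 percentage points to 3 points between 8.00 min and 15.0 min. That gives a rough half-life of 3.01 min. The asked time is 13.3 of these, so put G on its level. For Q take delta, which reads 0% at 40.0 min, though the flask has less L; the flask's L still covers more of its Q than eta's does, and eta's Q reads 9% at 40.0 min.

The forecast gives 55% and 98%: “G should sit near the excess-L plateau”. My level stands 2 points above it, against a scatter of 1.5 points, and my Q, near zero, stands below the 2.00% that the forecast leaves.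

The flask gives G 56.0% with 99.9% of Q reacted, under this scheme:

    J ⇌ L, rate k1*([J] - [L]/K1) per volume of the first phase (partition coefficient = 0.380, kL = 0.0576 min⁻¹)
    Q ⇌ D (K = 0.860, k = 0.0216 min⁻¹)
    Q + J → G (k = 43.1 M⁻¹ min⁻¹)
    G ⇌ X (K = 0.760, k = 0.0673 min⁻¹)

G and X relax with a half-life of 4.45 min, short against 40 min. The level of 57.0% stands 1 point above the flask. Put the plateau share on the neighbour with 0.12 M of Q, where L is the smaller charge: the share times 0.500 gives 28.5%, and that neighbour holds G 28.5% at 40.0 min.

The numbers in the tables come from a simulation for an exercise, and the scatter is random.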